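**Retrosynthetic overview**
1. The target is unmasked in one fluoride step from a silicon-protected 2,4-dialkoxypyridine N-oxide. The N–O bond is bought in and the pyridone ring is never built. The C3–acyl and C5–carbinol bonds come from two iodine–magnesium exchanges on a 3,5-diiodopyridine N-oxide.
2. The C3 partner is a trans-decalin aldehyde, made by an iminium-catalysed intramolecular Diels–Alder reaction of a (6R)-trienal; both carbocycles close at once (first rings formed).
3. The trienal comes from (R)-citronellal by cross-metathesis and Wittig olefination; citronellal comes from geranial by organocatalytic transfer hydrogenation (first stereocentre).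
4. The C5 partner is a trans-epoxy ketone from (S)-4-silyloxycyclohexenone, which comes from achiral 4-silyloxycyclohexanone by a new amine-catalysed desymmetrising selenenylation–elimination; the oxirane is formed second.
5. Order: decalin, oxirane, union at C3, union at C5, oxidation to the ketone, unmasking of the N-hydroxypyridone.

Assumption: geranial (the E isomer of citral), N-methoxy-N-methylacrylamide, (E)-but-2-enyl(triphenyl)phosphonium chloride, 4-(tert-butyldimethylsilyloxy)cyclohexanone and 2-chloro-4-nitropyridine 1-oxide are bought.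

**Route**

Step 1
Reactants: 1 geranial [(2E)-3,7-dimethylocta-2,6-dienal]
Product: 2 (R)-citronellal [(3R)-3,7-dimethyloct-6-enal]
Conditions: morpholinium (R)-3,3'-bis(2,4,6-triisopropylphenyl)-1,1'-binaphthyl-2,2'-diyl phosphate (10 mol%), Hantzsch ester (diethyl 2,6-dimethyl-1,4-dihydropyridine-3,5-dicarboxylate, 1.1 equiv), THF, 23 °C
Reagents that add atoms: none
Why: Asymmetric counteranion-directed iminium catalysis (organocatalytic transfer hydrogenation): the chiral phosphate paired with the morpholinium iminium ion of 1 steers hydride transfer from the Hantzsch ester to one face of C3 and sets the (R)-methyl stereocentre (about 90% ee expected), the first stereocentre of the route.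

Step 2
Reactants: 2 (R)-citronellal; 3 N-methoxy-N-methylacrylamide (N-methoxy-N-methylprop-2-enamide, 3 equiv)
Product: 4 (2E,6R)-N-methoxy-N,6-dimethyl-8-oxooct-2-enamide
Conditions: second-generation Hoveyda–Grubbs catalyst [RuCl2(H2IMes)(=CH-C6H4-2-O-i-Pr)] (5 mol%), CH2Cl2, 40 °C
Reagents that add atoms: none
Why: Olefin cross-metathesis of the trisubstituted prenyl terminus with an electron-poor acrylamide is selective because neither partner homodimerises readily, volatile isobutene drives it forward, the E-enamide is favoured, and the aldehyde and C6 are untouched.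

Step 3
Reactants: 4 (2E,6R)-N-methoxy-N,6-dimethyl-8-oxooct-2-enamide; 5 (E)-but-2-en-1-yl(triphenyl)phosphonium chloride (1.3 equiv)
Product: 8 (2E,6R,8E,10E)-N-methoxy-N,6-dimethyldodeca-2,8,10-trienamide, via crotylidene ylide 6 (not isolated), via 8Z-trienamide 7 (not isolated)
Conditions: KN(SiMe3)2, THF, −78 → 0 °C; then I2 (5 mol%), CH2Cl2, visible light, 23 °C
Reagents that add atoms: none
Why: Wittig olefination of the saturated aldehyde by the semistabilised allylic ylide (much faster than attack on the Weinreb amide at −78 °C) gives an 8E/8Z mixture, and iodine-catalysed photoequilibration converts the 8Z isomer into the thermodynamically preferred (8E,10E)-diene without touching C6.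

Step 4
Reactants: 8 (2E,6R,8E,10E)-N-methoxy-N,6-dimethyldodeca-2,8,10-trienamide
Product: 9 (2E,6R,8E,10E)-6-methyldodeca-2,8,10-trienal
Conditions: i-Bu2AlH (1.3 equiv), THF, −78 °C; aq. potassium sodium tartrate
Reagents that add atoms: none
Why: Partial reduction of a Weinreb amide: the chelated aluminium adduct survives until work-up, so the enal is released without over-reduction and the diene and C6 are unaffected.

Step 5
Reactants: 9 (2E,6R,8E,10E)-6-methyldodeca-2,8,10-trienal
Product: 10 (1R,2R,4aS,6R,8aR)-2,6-dimethyl-1,2,4a,5,6,7,8,8a-octahydronaphthalene-1-carbaldehyde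
Conditions: (2R,5R)-5-benzyl-2-tert-butyl-3-methylimidazolidin-4-one·TfOH (20 mol%), MeCN/H2O (98:2), 5 °C
Reagents that add atoms: none
Why: Iminium-catalysed (organocatalytic) intramolecular Diels–Alder reaction: the (E)-iminium ion lowers the enal LUMO and its benzyl group blocks one face, so the tethered (E,E)-diene adds endo to the open face and sets C1, C2, C4a and C8a of the trans-decalin, and this facial sense is matched by the chair-like tether that keeps the C6 methyl equatorial, which sends the minor enantiomer of 9 mainly to separable diastereomers.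

Step 6
Reactants: 11 4-{[tert-butyl(dimethyl)silyl]oxy}cyclohexan-1-one
Product: 14 (4S)-4-{[tert-butyl(dimethyl)silyl]oxy}cyclohex-2-en-1-one, via trans-selenide 12 (not isolated), via selenoxide 13 (not isolated)
Conditions: N-(phenylseleno)phthalimide (1.05 equiv), (S)-N-(pyrrolidin-2-ylmethyl)trifluoromethanesulfonamide (20 mol%), CH2Cl2, −20 °C; then H2O2 (30% aq.), pyridine, 0 → 23 °C
Reagents that add atoms: none
Why: Proposed new method: enamine catalysis turns the achiral ketone into two rapidly equilibrating enantiotopic enamines, the sulfonamide N–H hydrogen bond delivers the phenylselenyl cation to one enamine face, and only the enamine for which this is the axial face anti to the equatorial 4-silyloxy group reacts fast, so C–Se bond formation picks one α-methylene and thereby fixes C4 as S (trans-selenide 12), after which oxidation to selenoxide 13 and syn-elimination remove the selenium-bearing centre but keep C4, a net enantioselective desaturation; the closest known reaction types are amine-catalysed α-selenenylation of aldehydes and ketones, amine-catalysed desymmetrising α-functionalisation (aldol, aminoxylation) of 4-substituted cyclohexanones and selenoxide syn-elimination.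

Step 7
Reactants: 14 (4S)-4-{[tert-butyl(dimethyl)silyl]oxy}cyclohex-2-en-1-one
Product: 15 (1R,5S,6S)-5-{[tert-butyl(dimethyl)silyl]oxy}-7-oxabicyclo[4.1.0]heptan-2-one
Conditions: H2O2 (30% aq.), benzyltrimethylammonium hydroxide (cat.), THF, 0 °C
Reagents that add atoms: hydrogen peroxide, OO
Why: Weitz–Scheffer nucleophilic epoxidation: hydroperoxide adds to the enone anti to the bulky silyloxy group at C4 and the enolate closes the oxirane on that face, giving the epoxide trans to the silyl ether and fixing both oxirane carbons from the existing centre.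

Step 8
Reactants: 16 2-chloro-4-nitropyridine 1-oxide
Product: 18 2,4-bis[2-(trimethylsilyl)ethoxy]pyridine 1-oxide, via 2-chloro-4-silylethoxy N-oxide 17 (not isolated)
Conditions: Me3SiCH2CH2OH (2.3 equiv), NaH (2.3 equiv), THF, 0 → 45 °C
Reagents that add atoms: 2-(trimethylsilyl)ethanol, C[Si](C)(C)CCO
Why: Twofold nucleophilic aromatic substitution on the N-oxide-activated ring: the alkoxide displaces the 4-nitro group first and the 2-chloride second, installing both fluoride-labile ethers while keeping the N–O bond that becomes the N-hydroxy group; no stereocentre is formed.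

Step 9
Reactants: 18 2,4-bis[2-(trimethylsilyl)ethoxy]pyridine 1-oxide
Product: 20 3,5-diiodo-2,4-bis[2-(trimethylsilyl)ethoxy]pyridine 1-oxide, via 5-iodo N-oxide 19 (not isolated)
Conditions: N-iodosuccinimide (2.2 equiv), CF3CO2H (10 mol%), MeCN, 23 °C, dark
Reagents that add atoms: N-iodosuccinimide, O=C1CCC(=O)N1I
Why: Electrophilic aromatic iodination: C5 and then C3 are the only positions ortho or para to both alkoxy donors, so they are iodinated in turn and C6 is left alone; no stereocentre is formed.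

Step 10
Reactants: 20 3,5-diiodo-2,4-bis[2-(trimethylsilyl)ethoxy]pyridine 1-oxide; 10 (1R,2R,4aS,6R,8aR)-2,6-dimethyl-1,2,4a,5,6,7,8,8a-octahydronaphthalene-1-carbaldehyde (0.9 equiv)
Product: 22 3-{[(1R,2R,4aS,6R,8aR)-2,6-dimethyl-1,2,4a,5,6,7,8,8a-octahydronaphthalen-1-yl](hydroxy)methyl}-5-iodo-2,4-bis[2-(trimethylsilyl)ethoxy]pyridine 1-oxide (both carbinol epimers), via 3-pyridylmagnesium chloride 21 (not isolated)
Conditions: i-PrMgCl·LiCl (1.05 equiv), THF, −78 °C, 15 min; then 10, −78 → −20 °C; aq. NH4Cl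
Reagents that add atoms: none
Why: Iodine–magnesium exchange followed by Grignard addition to the aldehyde: the reversible exchange settles on the C3 magnesium species, which is stabilised by two flanking alkoxy groups and forms faster at −78 °C than deprotonation at C6 next to the N-oxide, and it adds to the hindered aldehyde without epimerising C1; the new carbinol centre is left as a mixture because step 12 removes it.

Step 11
Reactants: 22 the iodo carbinol from step 10; 15 (1R,5S,6S)-5-{[tert-butyl(dimethyl)silyl]oxy}-7-oxabicyclo[4.1.0]heptan-2-one (1.3 equiv)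
Product: 24 5-[(1R,2R,5S,6S)-5-{[tert-butyl(dimethyl)silyl]oxy}-2-hydroxy-7-oxabicyclo[4.1.0]heptan-2-yl]-3-{[(1R,2R,4aS,6R,8aR)-2,6-dimethyl-1,2,4a,5,6,7,8,8a-octahydronaphthalen-1-yl](hydroxy)methyl}-2,4-bis[2-(trimethylsilyl)ethoxy]pyridine 1-oxide, via bis-magnesium intermediate 23 (not isolated)
Conditions: i-PrMgCl·LiCl (2.1 equiv), THF, −78 → −40 °C; LaCl3·2LiCl (1.0 equiv); then 15, −78 → −20 °C; aq. NH4Cl
Reagents that add atoms: none
Why: A second iodine–magnesium exchange (the first equivalent of Grignard reagent deprotonates the hydroxyl) and lanthanum-promoted 1,2-addition to the ketone: the aryl nucleophile attacks the carbonyl of 15 anti to the oxirane oxygen, which sets the tertiary carbinol with its hydroxyl cis to the epoxide and trans to the silyl ether, while LaCl3·2LiCl suppresses enolisation and epoxide opening.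

Step 12
Reactants: 24 the diol from step 11
Product: 25 5-[(1R,2R,5S,6S)-5-{[tert-butyl(dimethyl)silyl]oxy}-2-hydroxy-7-oxabicyclo[4.1.0]heptan-2-yl]-3-[(1R,2R,4aS,6R,8aR)-2,6-dimethyl-1,2,4a,5,6,7,8,8a-octahydronaphthalene-1-carbonyl]-2,4-bis[2-(trimethylsilyl)ethoxy]pyridine 1-oxide
Conditions: Dess–Martin periodinane (1.5 equiv), NaHCO3, CH2Cl2, 0 → 23 °C
Reagents that add atoms: none
Why: Dess–Martin oxidation turns the secondary carbinol into the ketone and so removes the stereorandom centre, while the tertiary alcohol, epoxide, N-oxide, alkene and silyl groups are inert under bicarbonate buffering.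

Step 13
Reactants: 25 the ketone from step 12
Product: 27 5-[(1R,2R,5S,6R)-2,5-dihydroxy-7-oxabicyclo[4.1.0]heptan-2-yl]-3-[(1R,2R,4aS,6R,8aR)-2,6-dimethyl-1,2,4a,5,6,7,8,8a-octahydronaphthalene-1-carbonyl]-1,4-dihydroxypyridin-2(1H)-one (target), via TBS ether of the target 26 (not isolated)
Conditions: Bu4NF (6 equiv), AcOH (4 equiv), THF, 0 → 30 °C
Reagents that add atoms: none
Why: Fluoride-induced β-elimination of the two 2-(trimethylsilyl)ethyl ethers releases ethene and fluorotrimethylsilane and unveils the 4-hydroxyl and the 2-oxido N-oxide (the tautomer of the 1-hydroxy-2-pyridone), the same reagent cleaves the TBS ether, and the acetic acid buffer keeps alkoxides protonated so that neither Payne rearrangement nor epoxide opening occurs and no stereocentre is touched.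

**Compound list**

1 | geranial, (2E)-3,7-dimethylocta-2,6-dienal | CC(C)=CCC/C(C)=C/C=O | starting material
2 | (R)-citronellal, (3R)-3,7-dimethyloct-6-enal | O=CC[C@H](C)CCC=C(C)C | intermediate
3 | N-methoxy-N-methylprop-2-enamide | C=CC(=O)N(C)OC | starting material
4 | (2E,6R)-N-methoxy-N,6-dimethyl-8-oxooct-2-enamide | O=CC[C@H](C)CC/C=C/C(=O)N(C)OC | intermediate
5 | (E)-but-2-en-1-yl(triphenyl)phosphonium chloride | C/C=C/C[P+](c1ccccc1)(c1ccccc1)c1ccccc1.[Cl-] | starting material
6 | (E)-but-2-en-1-ylidene(triphenyl)phosphorane | C/C=C/C=P(c1ccccc1)(c1ccccc1)c1ccccc1 | intermediate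
7 | (2E,6R,8Z,10E)-N-methoxy-N,6-dimethyldodeca-2,8,10-trienamide | C/C=C/C=C\C[C@H](C)CC/C=C/C(=O)N(C)OC | intermediate
8 | (2E,6R,8E,10E)-N-methoxy-N,6-dimethyldodeca-2,8,10-trienamide | C/C=C/C=C/C[C@H](C)CC/C=C/C(=O)N(C)OC | intermediate
9 | (2E,6R,8E,10E)-6-methyldodeca-2,8,10-trienal | C/C=C/C=C/C[C@H](C)CC/C=C/C=O | intermediate
10 | (1R,2R,4aS,6R,8aR)-2,6-dimethyl-1,2,4a,5,6,7,8,8a-octahydronaphthalene-1-carbaldehyde | C[C@@H]1CC[C@H]2[C@H](C=O)[C@H](C)C=C[C@@H]2C1 | intermediate
11 | 4-{[tert-butyl(dimethyl)silyl]oxy}cyclohexan-1-one | O=C1CCC(O[Si](C)(C)C(C)(C)C)CC1 | starting material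
12 | (2R,4S)-4-{[tert-butyl(dimethyl)silyl]oxy}-2-(phenylselanyl)cyclohexan-1-one | O=C1CC[C@H](O[Si](C)(C)C(C)(C)C)C[C@H]1[Se]c1ccccc1 | intermediate
13 | (2R,4S)-2-(benzeneseleninyl)-4-{[tert-butyl(dimethyl)silyl]oxy}cyclohexan-1-one (both configurations at selenium) | O=C1CC[C@H](O[Si](C)(C)C(C)(C)C)C[C@H]1[Se](=O)c1ccccc1 | intermediate
14 | (4S)-4-{[tert-butyl(dimethyl)silyl]oxy}cyclohex-2-en-1-one | O=C1CC[C@H](O[Si](C)(C)C(C)(C)C)C=C1 | intermediate
15 | (1R,5S,6S)-5-{[tert-butyl(dimethyl)silyl]oxy}-7-oxabicyclo[4.1.0]heptan-2-one | O=C1CC[C@H](O[Si](C)(C)C(C)(C)C)[C@H]2O[C@@H]12 | intermediate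
16 | 2-chloro-4-nitropyridine 1-oxide | [O-][n+]1ccc(cc1Cl)[N+](=O)[O-] | starting material
17 | 2-chloro-4-[2-(trimethylsilyl)ethoxy]pyridine 1-oxide | [O-][n+]1ccc(OCC[Si](C)(C)C)cc1Cl | intermediate
18 | 2,4-bis[2-(trimethylsilyl)ethoxy]pyridine 1-oxide | [O-][n+]1ccc(OCC[Si](C)(C)C)cc1OCC[Si](C)(C)C | intermediate
19 | 5-iodo-2,4-bis[2-(trimethylsilyl)ethoxy]pyridine 1-oxide | [O-][n+]1cc(I)c(OCC[Si](C)(C)C)cc1OCC[Si](C)(C)C | intermediate
20 | 3,5-diiodo-2,4-bis[2-(trimethylsilyl)ethoxy]pyridine 1-oxide | [O-][n+]1cc(I)c(OCC[Si](C)(C)C)c(I)c1OCC[Si](C)(C)C | intermediate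
21 | chloro{5-iodo-1-oxido-2,4-bis[2-(trimethylsilyl)ethoxy]pyridin-1-ium-3-yl}magnesium | [O-][n+]1cc(I)c(OCC[Si](C)(C)C)c([Mg]Cl)c1OCC[Si](C)(C)C | intermediate
22 | 3-{[(1R,2R,4aS,6R,8aR)-2,6-dimethyl-1,2,4a,5,6,7,8,8a-octahydronaphthalen-1-yl](hydroxy)methyl}-5-iodo-2,4-bis[2-(trimethylsilyl)ethoxy]pyridine 1-oxide (both carbinol epimers) | C[C@@H]1CC[C@H]2[C@H](C(O)c3c(OCC[Si](C)(C)C)[n+]([O-])cc(I)c3OCC[Si](C)(C)C)[C@H](C)C=C[C@@H]2C1 | intermediate
23 | chloromagnesium alkoxide of 22 carrying a chloromagnesio group at C5 in place of iodine | C[C@@H]1CC[C@H]2[C@H](C(O[Mg]Cl)c3c(OCC[Si](C)(C)C)[n+]([O-])cc([Mg]Cl)c3OCC[Si](C)(C)C)[C@H](C)C=C[C@@H]2C1 | intermediate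
24 | 5-[(1R,2R,5S,6S)-5-{[tert-butyl(dimethyl)silyl]oxy}-2-hydroxy-7-oxabicyclo[4.1.0]heptan-2-yl]-3-{[(1R,2R,4aS,6R,8aR)-2,6-dimethyl-1,2,4a,5,6,7,8,8a-octahydronaphthalen-1-yl](hydroxy)methyl}-2,4-bis[2-(trimethylsilyl)ethoxy]pyridine 1-oxide (both carbinol epimers) | C[C@@H]1CC[C@H]2[C@H](C(O)c3c(OCC[Si](C)(C)C)[n+]([O-])cc([C@]4(O)CC[C@H](O[Si](C)(C)C(C)(C)C)[C@H]5O[C@H]54)c3OCC[Si](C)(C)C)[C@H](C)C=C[C@@H]2C1 | intermediate
25 | 5-[(1R,2R,5S,6S)-5-{[tert-butyl(dimethyl)silyl]oxy}-2-hydroxy-7-oxabicyclo[4.1.0]heptan-2-yl]-3-[(1R,2R,4aS,6R,8aR)-2,6-dimethyl-1,2,4a,5,6,7,8,8a-octahydronaphthalene-1-carbonyl]-2,4-bis[2-(trimethylsilyl)ethoxy]pyridine 1-oxide | C[C@@H]1CC[C@H]2[C@H](C(=O)c3c(OCC[Si](C)(C)C)[n+]([O-])cc([C@]4(O)CC[C@H](O[Si](C)(C)C(C)(C)C)[C@H]5O[C@H]54)c3OCC[Si](C)(C)C)[C@H](C)C=C[C@@H]2C1 | intermediate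
26 | 5-[(1R,2R,5S,6S)-5-{[tert-butyl(dimethyl)silyl]oxy}-2-hydroxy-7-oxabicyclo[4.1.0]heptan-2-yl]-3-[(1R,2R,4aS,6R,8aR)-2,6-dimethyl-1,2,4a,5,6,7,8,8a-octahydronaphthalene-1-carbonyl]-1,4-dihydroxypyridin-2(1H)-one | C[C@@H]1CC[C@H]2[C@H](C(=O)c3c(O)c([C@]4(O)CC[C@H](O[Si](C)(C)C(C)(C)C)[C@H]5O[C@H]54)cn(O)c3=O)[C@H](C)C=C[C@@H]2C1 | intermediate
27 | 5-[(1R,2R,5S,6R)-2,5-dihydroxy-7-oxabicyclo[4.1.0]heptan-2-yl]-3-[(1R,2R,4aS,6R,8aR)-2,6-dimethyl-1,2,4a,5,6,7,8,8a-octahydronaphthalene-1-carbonyl]-1,4-dihydroxypyridin-2(1H)-one | C[C@@H]1CC[C@H]2[C@H](C(=O)c3c(O)c([C@]4(O)CC[C@H](O)[C@H]5O[C@H]54)cn(O)c3=O)[C@H](C)C=C[C@@H]2C1 | target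

**Step count and risks**

Total: 13 steps. Longest linear sequence: 9 steps (steps 1–5, then 10–13).

The three steps most likely to fail:

Step 6 (the proposed new desymmetrising selenenylation–elimination). The trans:cis ratio of the selenenylation becomes the enantiomer ratio of 14 and is untested; bis-selenenylation is also possible. The fallback uses known chemistry, sets out from 11 and comes back at 14. Ketone 11 is deprotonated enantioselectively with lithium (R,R)-bis(1-phenylethyl)amide in the presence of Me3SiCl (THF, −78 °C), the established chiral-base desymmetrisation of 4-substituted cyclohexanones, to give the silyl enol ether (S)-tert-butyl(dimethyl){[4-(trimethylsilyloxy)cyclohex-3-en-1-yl]oxy}silane F1. Saegusa–Ito oxidation (Pd(OAc)2 10 mol%, O2, DMSO, 23 °C) then gives 14.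

Step 11 (second exchange and ketone addition). The exchange at C5 must beat magnesiation at C6 next to the N-oxide in a substrate that already carries a magnesium alkoxide, and the addition must be face-selective without opening the epoxide. The fallback reverses the order of the two unions, sets out from 18 and comes back at 24. Compound 18 is mono-iodinated (N-iodosuccinimide, 1.0 equiv) and the 5-iodide 19 is isolated. Iodine–magnesium exchange on this simple, hydroxyl-free iodide (i-PrMgCl·LiCl, −78 °C, used in excess over the ketone) and LaCl3·2LiCl-promoted addition to 15 give 5-[(1R,2R,5S,6S)-5-{[tert-butyl(dimethyl)silyl]oxy}-2-hydroxy-7-oxabicyclo[4.1.0]heptan-2-yl]-2,4-bis[2-(trimethylsilyl)ethoxy]pyridine 1-oxide F2. Iodination at the only remaining activated position (N-iodosuccinimide, MeCN, no acid) gives 5-[(1R,2R,5S,6S)-5-{[tert-butyl(dimethyl)silyl]oxy}-2-hydroxy-7-oxabicyclo[4.1.0]heptan-2-yl]-3-iodo-2,4-bis[2-(trimethylsilyl)ethoxy]pyridine 1-oxide F3. A second exchange at the doubly alkoxy-flanked C3 (i-PrMgCl·LiCl, 2.1 equiv) and addition to 10 give 24.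

Step 2 (cross-metathesis). A trisubstituted alkene with a free aldehyde present may stall or give E/Z mixtures. The fallback replaces metathesis by oxidative cleavage, sets out from 2 and comes back at 9 (4, 7, 8 and step 4 are bypassed). Wittig reaction of 2 with ylide 6 (from 5 and KN(SiMe3)2), followed by the same iodine equilibration, gives (2E,4E,7R)-7,11-dimethyldodeca-2,4,10-triene F4. The more electron-rich trisubstituted alkene is epoxidised selectively with mCPBA (1.0 equiv, CH2Cl2, −20 °C) to 2,2-dimethyl-3-[(3R,5E,7E)-3-methylnona-5,7-dien-1-yl]oxirane F5. Periodic acid (H5IO6, THF/Et2O, 0 °C) cleaves the epoxide to (4R,6E,8E)-4-methyldeca-6,8-dienal F6. Wittig reaction with (triphenylphosphoranylidene)acetaldehyde (toluene, 80 °C) gives 9.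

**Further compounds**

F1 | step 6 | (S)-tert-butyl(dimethyl){[4-(trimethylsilyloxy)cyclohex-3-en-1-yl]oxy}silane | C[Si](C)(C)OC1=CC[C@@H](O[Si](C)(C)C(C)(C)C)CC1
F2 | step 11 | 5-[(1R,2R,5S,6S)-5-{[tert-butyl(dimethyl)silyl]oxy}-2-hydroxy-7-oxabicyclo[4.1.0]heptan-2-yl]-2,4-bis[2-(trimethylsilyl)ethoxy]pyridine 1-oxide | [O-][n+]1cc([C@]2(O)CC[C@H](O[Si](C)(C)C(C)(C)C)[C@H]3O[C@H]32)c(OCC[Si](C)(C)C)cc1OCC[Si](C)(C)C
F3 | step 11 | 5-[(1R,2R,5S,6S)-5-{[tert-butyl(dimethyl)silyl]oxy}-2-hydroxy-7-oxabicyclo[4.1.0]heptan-2-yl]-3-iodo-2,4-bis[2-(trimethylsilyl)ethoxy]pyridine 1-oxide | [O-][n+]1cc([C@]2(O)CC[C@H](O[Si](C)(C)C(C)(C)C)[C@H]3O[C@H]32)c(OCC[Si](C)(C)C)c(I)c1OCC[Si](C)(C)C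
F4 | step 2 | (2E,4E,7R)-7,11-dimethyldodeca-2,4,10-triene | C/C=C/C=C/C[C@H](C)CCC=C(C)C
F5 | step 2 | 2,2-dimethyl-3-[(3R,5E,7E)-3-methylnona-5,7-dien-1-yl]oxirane (both oxirane epimers) | C/C=C/C=C/C[C@H](C)CCC1OC1(C)C
F6 | step 2 | (4R,6E,8E)-4-methyldeca-6,8-dienal | C/C=C/C=C/C[C@H](C)CCC=O
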